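**Assumption:** the SMILES contains no stereocentre and no configurationally stable axis, so the target is achiral and "single enantiomer" is taken to mean the constitution exactly as drawn.

## Retrosynthetic overview

1. The usual aryl–O coupling of two bromoarenes (Ullmann, SNAr, diaryliodonium) is avoided; the tetrasubstituted phenol ring is not aromatic until the last step.
2. Target ⇐ HBr loss and tautomerisation of a 3,6,6-tribromo-2-aryloxycyclohex-2-enone (C=O → OH, vinyl Br → C3–Br, CBr2 → C6–Br).
3. That enone ⇐ double α′-bromination of a 3-bromo-2-aryloxycyclohex-2-enone ⇐ deoxybromination of a 2-aryloxycyclohexane-1,3-dione.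
4. The ether C–O bond ⇐ Rh-carbenoid O–H insertion of 2-diazocyclohexane-1,3-dione into 2,4-dibromophenol.
5. Ring order: the 2,4-dibromophenoxy ring is bought intact; the other ring is bought as cyclohexane-1,3-dione and aromatised last.

## Route

Step 1
Reactants: 1 cyclohexane-1,3-dione
Product: 2 2-diazocyclohexane-1,3-dione
Conditions: p-ABSA (1.05 equiv), Et3N (1.2 equiv), MeCN, 0 °C → rt
Reagents that add atoms: 4-acetamidobenzenesulfonyl azide (p-ABSA), CC(=O)Nc1ccc(cc1)S(=O)(=O)N=[N+]=[N-]
Why: Regitz diazo transfer, in which the dione enolate attacks the terminal azide nitrogen and the triazene collapses to the diazo dione and the sulfonamide; no stereocentre is involved.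

Step 2
Reactants: 2 2-diazocyclohexane-1,3-dione; 3 2,4-dibromophenol (2 equiv)
Product: 4 2-(2,4-dibromophenoxy)-3-hydroxycyclohex-2-en-1-one (enol form of 2-(2,4-dibromophenoxy)cyclohexane-1,3-dione)
Conditions: Rh2(OAc)4 (2 mol %), PhCF3, 80 °C, slow addition of 2 to 3; product extracted into aq NaHCO3, then acidified
Reagents that add atoms: none
Why: Rh(II)-carbenoid O–H insertion (oxonium ylide, then 1,2-proton shift) of the acceptor/acceptor carbenoid into the phenol, with aryl C–H attack disfavoured because the para and one ortho position of 3 are blocked and the ring is deactivated; no stereocentre is formed.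

Step 3
Reactants: 4 2-(2,4-dibromophenoxy)-3-hydroxycyclohex-2-en-1-one
Product: 5 3-bromo-2-(2,4-dibromophenoxy)cyclohex-2-en-1-one
Conditions: (COBr)2 (1.3 equiv), DMF (cat.), CH2Cl2, 0 °C → rt
Reagents that add atoms: oxalyl bromide, BrC(=O)C(=O)Br
Why: Vilsmeier-type deoxybromination of a vinylogous acid (O-activation, then addition–elimination of bromide) gives the β-bromoenone, and the symmetry of the dione allows only one regioisomer.

Step 4
Reactants: 5 3-bromo-2-(2,4-dibromophenoxy)cyclohex-2-en-1-one
Product: 7 3,6,6-tribromo-2-(2,4-dibromophenoxy)cyclohex-2-en-1-one, via rac-3,6-dibromo-2-(2,4-dibromophenoxy)cyclohex-2-en-1-one 6 (not isolated)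
Conditions: LiHMDS (1.05 equiv), THF, −78 °C; NBS (1.0 equiv); LiHMDS (1.1 equiv), −78 °C; NBS (1.1 equiv), −78 → −40 °C; aq NH4Cl
Reagents that add atoms: N-bromosuccinimide, O=C1CCC(=O)N1Br
Why: Kinetic α′-enolate bromination run twice in one flask, since C2 has no hydrogen and LiHMDS at −78 °C removes the C6 proton, NBS gives 6, and its more acidic remaining C6–H is removed and brominated again to the gem-dibromide; the racemic C6 centre of 6 is erased.

Step 5
Reactants: 7 3,6,6-tribromo-2-(2,4-dibromophenoxy)cyclohex-2-en-1-one
Product: 9 3,6-dibromo-2-(2,4-dibromophenoxy)phenol, via 3,6-dibromo-2-(2,4-dibromophenoxy)cyclohexa-2,5-dien-1-one 8 (not isolated)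
Conditions: DBU (2.5 equiv), THF, 0 °C → rt; then 1 M HCl
Reagents that add atoms: none
Why: E2 dehydrobromination across C5–C6 gives dienone 8, the keto tautomer of a phenol, which aromatises irreversibly (dehydrohalogenative aromatisation of a 6,6-dibromocyclohexenone to an o-bromophenol), so the carbonyl becomes OH, one CBr2 bromine remains at C6 and the vinyl bromide becomes C3–Br; the product is achiral.

## Compound list

1 | cyclohexane-1,3-dione | O=C1CCCC(=O)C1 | starting material
2 | 2-diazocyclohexane-1,3-dione | O=C1CCCC(=O)C1=[N+]=[N-] | intermediate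
3 | 2,4-dibromophenol | Oc1ccc(Br)cc1Br | starting material
4 | 2-(2,4-dibromophenoxy)-3-hydroxycyclohex-2-en-1-one | O=C1CCCC(O)=C1Oc1ccc(Br)cc1Br | intermediate
5 | 3-bromo-2-(2,4-dibromophenoxy)cyclohex-2-en-1-one | O=C1CCCC(Br)=C1Oc1ccc(Br)cc1Br | intermediate
6 | rac-3,6-dibromo-2-(2,4-dibromophenoxy)cyclohex-2-en-1-one | O=C1C(Br)CCC(Br)=C1Oc1ccc(Br)cc1Br | intermediate (not isolated)
7 | 3,6,6-tribromo-2-(2,4-dibromophenoxy)cyclohex-2-en-1-one | O=C1C(Br)(Br)CCC(Br)=C1Oc1ccc(Br)cc1Br | intermediate
8 | 3,6-dibromo-2-(2,4-dibromophenoxy)cyclohexa-2,5-dien-1-one | O=C1C(Br)=CCC(Br)=C1Oc1ccc(Br)cc1Br | intermediate (not isolated)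
9 | 3,6-dibromo-2-(2,4-dibromophenoxy)phenol | Oc1c(Br)ccc(Br)c1Oc1ccc(Br)cc1Br | target

## Summary

Total step count: 5. Longest linear sequence: 5 (1 → 2 → 4 → 5 → 7 → 9).

**Three steps most likely to fail, with fallbacks**

Step 2 (carbenoid O–H insertion). The electron-poor, ortho-substituted phenol may be captured too slowly, letting Wolff rearrangement or insertion into the enol O–H of the product compete. The fallback builds the dione ring by Claisen condensation instead and sets out from 3. Commercial methyl 5-oxohexanoate is brominated at the methyl group (Br2, MeOH, 0 °C; minor 4-bromo isomer removed) to give methyl 6-bromo-5-oxohexanoate F1. Phenol 3 is O-alkylated with it (K2CO3, acetone) to give methyl 6-(2,4-dibromophenoxy)-5-oxohexanoate F2. KOtBu in THF then closes the six-membered ring by intramolecular acylation of the ArO–CH2 ketone enolate with the ester (Dieckmann-type), which gives 4 after acidification; the route is rejoined at compound 4.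

Step 4 (double α′-bromination). Proton transfer between enolate and bromoketone, or γ-enolisation, may give mixtures of un-, mono- and di-brominated material. The fallback aromatises first and brominates afterwards; it sets out from 5. CuBr2 (2.0 equiv) with LiBr in refluxing MeCN brominates C6 once (compound 6). Loss of HBr then gives 3-bromo-2-(2,4-dibromophenoxy)cyclohexa-2,5-dien-1-one F3, which tautomerises to 3-bromo-2-(2,4-dibromophenoxy)phenol F4. Amine-directed ortho-bromination (NBS, 10 mol % iPr2NH, CH2Cl2, 0 °C) then places bromine at the only free ortho position, not at the free para position, and the route is rejoined at 9.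

Step 5 (dehydrobromination/aromatisation). DBU could attack a bromine of the CBr2 group (reductive debromination) or the β-bromoenone carbon instead of effecting E2. The fallback replaces base-induced elimination with a selenoxide syn-elimination and sets out from 6, isolated by stopping step 4 after the first LiHMDS/NBS cycle. LiHMDS then PhSeBr (THF, −78 °C) gives rac-3,6-dibromo-2-(2,4-dibromophenoxy)-6-(phenylselanyl)cyclohex-2-en-1-one F5. H2O2 with pyridine in CH2Cl2 at 0 °C oxidises it to 3,6-dibromo-2-(2,4-dibromophenoxy)-6-(phenylseleninyl)cyclohex-2-en-1-one F6. F6 eliminates spontaneously towards C5–H to give dienone 8, and the route is rejoined at 8, which tautomerises to 9.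

## Further compounds

F1 | step 2 | methyl 6-bromo-5-oxohexanoate | COC(=O)CCCC(=O)CBr
F2 | step 2 | methyl 6-(2,4-dibromophenoxy)-5-oxohexanoate | COC(=O)CCCC(=O)COc1ccc(Br)cc1Br
F3 | step 4 | 3-bromo-2-(2,4-dibromophenoxy)cyclohexa-2,5-dien-1-one | O=C1C=CCC(Br)=C1Oc1ccc(Br)cc1Br
F4 | step 4 | 3-bromo-2-(2,4-dibromophenoxy)phenol | Oc1cccc(Br)c1Oc1ccc(Br)cc1Br
F5 | step 5 | rac-3,6-dibromo-2-(2,4-dibromophenoxy)-6-(phenylselanyl)cyclohex-2-en-1-one | O=C1C(Br)([Se]c2ccccc2)CCC(Br)=C1Oc1ccc(Br)cc1Br
F6 | step 5 | 3,6-dibromo-2-(2,4-dibromophenoxy)-6-(phenylseleninyl)cyclohex-2-en-1-one | O=C1C(Br)([Se](=O)c2ccccc2)CCC(Br)=C1Oc1ccc(Br)cc1Br
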